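**Retrosynthetic overview**
1. Target 17 ⇐ allylic alcohol 16 (O‑formylation) ⇐ alkyne 14 (Zr‑carboalumination/CH2O sets 13E) ⇐ ester 12 (C4 methylation sets C4).
2. Key disconnection: halim‑1(10)‑ene 12 ⇐ labdane‑type cis‑decalin carbinol 10, by a dehydrative 1,2‑methyl shift C10→C9 with loss of H‑1 (makes the C9 quaternary centre, C8 and the 1(10)‑olefin).
3. 10 ⇐ ketone 7 + C4 Grignard reagent 9; 7 ⇐ keto ester 6 (α‑methylation).
4. 6 ⇐ enone 4 + ketene silyl acetal 3 (enantioselective Mukaiyama–Michael sets C5; enolate ring closure gives the cis ring fusion).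
5. Ring order: ring B comes in with the enone, ring A is annulated in step 3, and the skeleton is reorganised in step 6.

**Assumptions**
- The target is read from the SMILES as (4S,5R,8R,9S,13E) in halimane numbering, which is (1S,5S,6R,8aR) in naphthalene numbering: H‑5 and the methyls on C4, C8 and C9 are on one face, the ester and the side chain on the other. Halimane/labdane locants are used in the text.
- The C‑silyl group of 8 is a protecting group; it is removed in step 7.
- Centres carried on purpose as epimer mixtures (C4 until step 7; C8 and C9 until step 6) carry no stereo mark in the SMILES. The change S→R at C8a between 12 and 13 is a CIP priority effect only.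

**Route**

Step 1
Reactants: 1 5-bromopentanoic acid
Product: 2 methyl 5-bromopentanoate
Conditions: MeOH, cat. H2SO4, reflux
Reagents that add atoms: methanol, CO
Why: Fischer esterification of the acid in methanol leaves the primary bromide untouched and forms no stereocentre.

Step 2
Reactants: 2 methyl 5-bromopentanoate
Product: 3 [(5-bromo-1-methoxypent-1-en-1-yl)oxy]trimethylsilane (E/Z mixture)
Conditions: LDA, TMSCl (in-situ quench), THF, −78 °C
Reagents that add atoms: chlorotrimethylsilane, C[Si](C)(C)Cl
Why: Kinetic ester enolate formation with in-situ O-silylation gives the ketene silyl acetal before the slow 4-exo-tet self-alkylation can compete, and its geometry is irrelevant because C4 is set later.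

Step 3
Reactants: 3 ketene silyl acetal; 4 2-methylcyclohex-2-en-1-one
Product: 6 methyl (4aR,8aS)-4a-methyl-5-oxodecahydronaphthalene-1-carboxylate (C1 epimers), via silyl enol ether adduct 5 (not isolated)
Conditions: chiral oxazaborolidinium triflimide (10 mol %, the enantiomer that gives (1S)-5), Ph3PO (25 mol %), toluene, −20 °C; then TBAF (anhydrous), THF, −20 °C to rt
Reagents that add atoms: none
Why: Catalytic enantioselective Mukaiyama–Michael addition (known for ketene silyl acetals and cyclic enones under chiral oxazaborolidinium Lewis acid catalysis) sets C5 by face-selective attack on the bound enone, and fluoride then frees the regiodefined enolate, which closes ring A by intramolecular 6-exo-tet C-alkylation on the face of the C5 tether, so the fusion is cis (H-5 and the angular methyl syn) and C10 follows from C5.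

Step 4
Reactants: 6 cis-decalone keto ester
Product: 7 methyl (4aR,8aS)-4a,6-dimethyl-5-oxodecahydronaphthalene-1-carboxylate (C1/C6 epimers)
Conditions: LDA, THF, −78 °C; MeI
Reagents that add atoms: iodomethane, CI
Why: Kinetic deprotonation occurs at C8, the only enolisable position of the ketone (more acidic than the ester), and enolate methylation installs C17, whose configuration does not matter because step 6 passes through the Δ8 olefin.

Step 5
Reactants: 7 methylated keto ester; 8 (4-bromobut-1-yn-1-yl)trimethylsilane
Product: 10 methyl (4aR,8aS)-5-hydroxy-4a,6-dimethyl-5-[4-(trimethylsilyl)but-3-yn-1-yl]decahydronaphthalene-1-carboxylate (C1/C5/C6 epimers), via Grignard reagent 9 (not isolated)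
Conditions: 8, Mg, THF; then 7, LaCl3·2LiCl (30 mol %), THF, −20 to 0 °C; H2O work-up
Reagents that add atoms: none
Why: Lanthanum-promoted Grignard 1,2-addition (oxophilic activation suppresses enolisation and favours the ketone over the ester) attaches C11–C14, and the carbinol configuration is irrelevant because C9 is ionised in step 6.

Step 6
Reactants: 10 tertiary carbinol (epimer mixture)
Product: 12 methyl (5S,6R,8aS)-5,6-dimethyl-5-[4-(trimethylsilyl)but-3-yn-1-yl]-1,2,3,5,6,7,8,8a-octahydronaphthalene-1-carboxylate (C1 epimers), via tetrasubstituted olefin 11 (not isolated)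
Conditions: confined chiral IDPi Brønsted acid (5 mol %, matched enantiomer), 5 Å MS, CHCl3, −20 °C to rt
Reagents that add atoms: none
Why: Proposed new method: a confined imidodiphosphorimidate acid first dehydrates the carbinol mixture to the tetrasubstituted Δ8 olefin 11 (which erases C8 and C9), then protonates C8 on the β-face while the axial angular methyl shifts anti-periplanar from C10 to C9 (σ-participation, so H-8 and the migrating methyl add anti across the olefin and C8 (R) and C9 (S) follow from C10), and the catalyst anion on the β-face removes the anti-periplanar H-1β to give the 1(10)-olefin instead of the 5(10)-isomer (H-5 is syn to the departed methyl); the closest known reactions are the Westphalen–Lettré and friedo backbone rearrangements and IDPi-catalysed Wagner–Meerwein shifts of simple olefins, which have not been shown as a stereoconvergent dehydrative methyl shift setting two stereocentres in a cis-decalin.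

Step 7
Reactants: 12 halimene ester (C1 epimers)
Product: 14 methyl (1S,5S,6R,8aR)-5-(but-3-yn-1-yl)-1,5,6-trimethyl-1,2,3,5,6,7,8,8a-octahydronaphthalene-1-carboxylate, via C-silyl alkyne 13 (not isolated)
Conditions: LDA, THF–DMPU, −78 to −40 °C; MeI; then MeOH, K2CO3, rt
Reagents that add atoms: iodomethane, CI
Why: In this ester enolate alkylation methyl iodide attacks the exocyclic C4 enolate equatorially, from the face of the pseudo-axial H-5 and anti to ring carbon C10 (A1,3-strain model with C6 eclipsing the enolate), which places the new methyl cis to H-5 and the ester axial (4S), and K2CO3 methanolysis then removes the C-silyl group.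

Step 8
Reactants: 14 terminal alkyne
Product: 16 methyl (1S,5S,6R,8aR)-5-[(3E)-5-hydroxy-3-methylpent-3-en-1-yl]-1,5,6-trimethyl-1,2,3,5,6,7,8,8a-octahydronaphthalene-1-carboxylate, via alkenylalane 15 (not isolated)
Conditions: AlMe3, Cp2ZrCl2 (20 mol %), CH2Cl2, 0 °C to rt; then (CH2O)n, THF, 0 °C; H2O work-up
Reagents that add atoms: trimethylaluminium, C[Al](C)C; formaldehyde (as paraformaldehyde), C=O
Why: Negishi zirconium-catalysed carboalumination adds methyl and aluminium syn across the terminal alkyne with aluminium at the terminus, and the alkenylalane reacts with formaldehyde with retention, which fixes the 13E olefin.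

Step 9
Reactants: 16 allylic alcohol
Product: 17 methyl (1S,5S,6R,8aR)-5-[(3E)-5-(formyloxy)-3-methylpent-3-en-1-yl]-1,5,6-trimethyl-1,2,3,5,6,7,8,8a-octahydronaphthalene-1-carboxylate (CNP0188193.1)
Conditions: acetic formic anhydride, pyridine, CH2Cl2, 0 °C
Reagents that add atoms: acetic formic anhydride, CC(=O)OC=O
Why: O-Formylation of the primary allylic alcohol by the mixed anhydride transfers the more electrophilic formyl group and touches no stereocentre.

**Compound list**
1 | 5-bromopentanoic acid | OC(=O)CCCCBr | starting material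
2 | methyl 5-bromopentanoate | COC(=O)CCCCBr | intermediate
3 | [(5-bromo-1-methoxypent-1-en-1-yl)oxy]trimethylsilane (E/Z mixture) | COC(=CCCCBr)O[Si](C)(C)C | intermediate
4 | 2-methylcyclohex-2-en-1-one | CC1=CCCCC1=O | starting material
5 | methyl 5-bromo-2-[(1S)-2-methyl-3-(trimethylsilyloxy)cyclohex-2-en-1-yl]pentanoate (C2 epimers) | COC(=O)C(CCCBr)[C@@H]1CCCC(O[Si](C)(C)C)=C1C | intermediate
6 | methyl (4aR,8aS)-4a-methyl-5-oxodecahydronaphthalene-1-carboxylate (cis-fused; C1 epimers) | COC(=O)C1CCC[C@@]2(C)C(=O)CCC[C@@H]12 | intermediate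
7 | methyl (4aR,8aS)-4a,6-dimethyl-5-oxodecahydronaphthalene-1-carboxylate (C1/C6 epimers) | COC(=O)C1CCC[C@@]2(C)C(=O)C(C)CC[C@@H]12 | intermediate
8 | (4-bromobut-1-yn-1-yl)trimethylsilane | C[Si](C)(C)C#CCCBr | starting material
9 | bromo[4-(trimethylsilyl)but-3-yn-1-yl]magnesium | C[Si](C)(C)C#CCC[Mg]Br | intermediate
10 | methyl (4aR,8aS)-5-hydroxy-4a,6-dimethyl-5-[4-(trimethylsilyl)but-3-yn-1-yl]decahydronaphthalene-1-carboxylate (C1/C5/C6 epimers) | COC(=O)C1CCC[C@@]2(C)C(O)(CCC#C[Si](C)(C)C)C(C)CC[C@@H]12 | intermediate
11 | methyl (4aR,8aS)-4a,6-dimethyl-5-[4-(trimethylsilyl)but-3-yn-1-yl]-1,2,3,4,4a,7,8,8a-octahydronaphthalene-1-carboxylate (C1 epimers) | COC(=O)C1CCC[C@@]2(C)C(CCC#C[Si](C)(C)C)=C(C)CC[C@@H]12 | intermediate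
12 | methyl (5S,6R,8aS)-5,6-dimethyl-5-[4-(trimethylsilyl)but-3-yn-1-yl]-1,2,3,5,6,7,8,8a-octahydronaphthalene-1-carboxylate (C1 epimers) | COC(=O)C1CCC=C2[C@H]1CC[C@@H](C)[C@]2(C)CCC#C[Si](C)(C)C | intermediate
13 | methyl (1S,5S,6R,8aR)-1,5,6-trimethyl-5-[4-(trimethylsilyl)but-3-yn-1-yl]-1,2,3,5,6,7,8,8a-octahydronaphthalene-1-carboxylate | COC(=O)[C@@]1(C)CCC=C2[C@H]1CC[C@@H](C)[C@]2(C)CCC#C[Si](C)(C)C | intermediate
14 | methyl (1S,5S,6R,8aR)-5-(but-3-yn-1-yl)-1,5,6-trimethyl-1,2,3,5,6,7,8,8a-octahydronaphthalene-1-carboxylate | COC(=O)[C@@]1(C)CCC=C2[C@H]1CC[C@@H](C)[C@]2(C)CCC#C | intermediate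
15 | (E)-alkenyldimethylalane from 14 (Al on C14, trans to C12) | COC(=O)[C@@]1(C)CCC=C2[C@H]1CC[C@@H](C)[C@]2(C)CC/C(C)=C/[Al](C)C | intermediate
16 | methyl (1S,5S,6R,8aR)-5-[(3E)-5-hydroxy-3-methylpent-3-en-1-yl]-1,5,6-trimethyl-1,2,3,5,6,7,8,8a-octahydronaphthalene-1-carboxylate | COC(=O)[C@@]1(C)CCC=C2[C@H]1CC[C@@H](C)[C@]2(C)CC/C(C)=C/CO | intermediate
17 | methyl (1S,5S,6R,8aR)-5-[(3E)-5-(formyloxy)-3-methylpent-3-en-1-yl]-1,5,6-trimethyl-1,2,3,5,6,7,8,8a-octahydronaphthalene-1-carboxylate | COC(=O)[C@@]1(C)CCC=C2[C@H]1CC[C@@H](C)[C@]2(C)CC/C(C)=C/COC=O | target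

**Step count**
Total: 9 steps. Longest linear sequence: 9 steps (1 → 17; the Grignard reagent 9 is made and used in the flask of step 5).

**Three steps most likely to fail**

Step 6 (the proposed new step). Likely failure modes are protonation of C8 from the wrong face (8-epimer), drift to the 5(10)-olefin on re-protonation, and capture of the C10 cation by the C4 ester.

Step 3. The α-methyl group of enone 4 may slow the catalysed Michael addition or lower its ee. The fallback sets out from 3 and runs the same catalysed addition on cyclohex-2-en-1-one F1, the substrate type for which this catalysis is established, to give the silyl enol ether F2. Fluoride closes ring A to the nor-methyl decalone F3. The angular methyl is then installed by thermodynamic enolate methylation (t-BuOK, MeI), which on 1-decalones gives mainly the cis-fused product. The sequence comes back at 6.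

Step 5. The ketone is flanked by a quaternary and a tertiary carbon, so enolisation or attack on the ester may win. The fallback sets out from 7, which is converted (KHMDS, PhNTf2) into the tetrasubstituted enol triflate F4. Iron-catalysed Kumada coupling (Fe(acac)3, THF/NMP, −30 °C, ester-tolerant) with Grignard reagent 9 gives the olefin 11 directly. 11 is then submitted to the step 6 conditions, where no dehydration is needed, so the sequence comes back at 11.

Further compounds
F1 | step 3 | cyclohex-2-en-1-one (purchased) | O=C1C=CCCC1
F2 | step 3 | methyl 5-bromo-2-[(1R)-3-(trimethylsilyloxy)cyclohex-2-en-1-yl]pentanoate (C2 epimers; same spatial arrangement at C1 as in 5) | COC(=O)C(CCCBr)[C@@H]1CCCC(O[Si](C)(C)C)=C1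
F3 | step 3 | methyl (8aR)-5-oxodecahydronaphthalene-1-carboxylate (C1/C4a epimers) | COC(=O)C1CCCC2C(=O)CCC[C@@H]12
F4 | step 5 | methyl (4aR,8aS)-4a,6-dimethyl-5-(trifluoromethylsulfonyloxy)-1,2,3,4,4a,7,8,8a-octahydronaphthalene-1-carboxylate (C1 epimers) | COC(=O)C1CCC[C@@]2(C)C(OS(=O)(=O)C(F)(F)F)=C(C)CC[C@@H]12
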